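The C40 skeleton is cut at C11'=C12' and C11=C12 into a C10 dialdehyde and two C15 phosphonium salts, and the route rests on building the ε ring from an open chain. One proton-initiated cation–olefin cyclisation of (E)-geranyl phenyl sulfone forms the C1'–C6' bond, closes the six-membered ε ring (C1'–C6') with its gem-dimethyl C1', leaves the C4'=C5' alkene and sets the C6' stereocentre under control of a chiral SnCl4-bound phenol. The precursor is an acyclic 1,5-diene whose trisubstituted ends become C1' and C5'/C6' and whose phenylsulfonyl group on C7' later serves as the C7' carbanion. The epoxy end comes from ketoisophorone by established steps.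

Key step: step 4

Remarks on the chemistry (assumptions):
- Carotenoid numbering is used, with primed locants for the ε half; the target is read as the all-E (3S,5R,6S,3'R,6'R) diester.
- The sense of induction in the key cyclisation is assumed to follow that of related proton-initiated polyprenoid cyclisations, in which the (R)-configured SnCl4-bound binaphthol acid builds the ring of the normal terpenoid series. Mapped onto C6', that folding is the antipode of the (6'R)-ε ring, so the (S)-acid is chosen.
- The geranyl sulfone is used as the pure E isomer, because the Z isomer would fold to the antipodal ring.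

Step 1
Reactants: 1 geraniol
Product: 2 geranyl bromide
Conditions: PBr3 (0.4 equiv), Et2O, −10 °C
Reagents that add atoms: phosphorus tribromide, BrP(Br)Br
Why: Nucleophilic substitution of the primary allylic alcohol through its phosphite ester at low temperature should give the primary bromide without allylic transposition or loss of the E geometry that the later chair folding needs.

Step 2
Reactants: 2 geranyl bromide; 3 sodium benzenesulfinate
Product: 4 (E)-geranyl phenyl sulfone
Conditions: DMF, 20 °C
Reagents that add atoms: none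
Why: SN2 S-alkylation of the ambident sulfinate by the soft allylic bromide in a dipolar aprotic solvent should give the sulfone as the primary E isomer, with both alkenes untouched.

Step 3
Reactants: 5 (S)-1,1'-bi-2-naphthol; 6 2-fluorobenzyl bromide
Product: 7 (S)-binaphthol mono(2-fluorobenzyl) ether
Conditions: K2CO3, acetone, reflux
Reagents that add atoms: none
Why: Williamson etherification of the mono-phenoxide with one equivalent of the benzylic bromide should stop at the monoether with the stereogenic axis untouched, and the ether is recovered after step 4.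

Step 4
Reactants: 4 (E)-geranyl phenyl sulfone
Product: 8 (R)-α-cyclogeranyl phenyl sulfone
Conditions: 7 (1.1 equiv, recovered), SnCl4 (1.0 equiv), toluene, −78 °C; then pyridine, aq NaHCO3
Reagents that add atoms: none
Why: Proposed new method: the phenol of 7, acidified by SnCl4 bound to its two oxygens and the fluorine, protonates C2' of the electron-rich C1'=C2' alkene while C6' of the C5'=C6' alkene bonds to C1' in an anti fashion, and the tertiary C5' cation then loses H-4' to the weakly basic SnCl4-bound phenoxide; the closest known reaction types are the racemic Brønsted-acid cyclisation of geranyl sulfones and enantioselective proton-initiated polyene cyclisations with chiral Lewis-acid-assisted Brønsted acids. The ε ring closes in a 6-endo-trig cation–olefin mode through a chair in which the E-placed CH2SO2Ph arm is equatorial. C6' is set by the chiral proton donor, because the face on which it delivers hydrogen to C2' decides, through the coupled anti addition across C1'=C2', which of the two enantiomeric chair folds and hence which face of C5'=C6' is used. The step needs chemoselective protonation of the terminal alkene, which the substrate secures because the allylic sulfone makes C5'=C6' electron-poor and binds SnCl4 only weakly. It also needs kinetic proton loss from the accessible C4' methylene and not from the hindered H-6' or the methyl group, which −78 °C and the non-basic counter-ion should favour; any exocyclic isomer is removed by chromatography.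

Step 5
Reactants: 8 (R)-α-cyclogeranyl phenyl sulfone
Product: 9 (R)-3'-oxo-α-cyclogeranyl phenyl sulfone
Conditions: Rh2(cap)4 (cap = caprolactamate, 1 mol %), t-BuOOH (70% in water, 5 equiv), 1,2-dichloroethane, 40 °C
Reagents that add atoms: tert-butyl hydroperoxide, CC(C)(C)OO
Why: Rh2(cap)4-catalysed radical allylic C–H oxidation by tert-butylperoxyl radicals should take the ring methylene C3' and not the hindered, sulfonyl-deactivated H-6', and the base-free medium avoids β-elimination of sulfinate and epimerisation of C6'.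

Step 6
Reactants: 9 (R)-3'-oxo-α-cyclogeranyl phenyl sulfone
Product: 10 (3'R,6'R)-3'-hydroxy-α-cyclogeranyl phenyl sulfone
Conditions: LiBH(s-Bu)3, THF, −78 °C; then H2O
Reagents that add atoms: none
Why: 1,2-Hydride reduction of the β,β-disubstituted enone by the bulky LiBH(s-Bu)3 should occur on the face opposite the pseudo-axial C1' methyl group, which lies anti to the pseudo-axial CH2SO2Ph arm, so that the new hydroxyl at C3' is trans to that arm (3'R, substrate control).

Step 7
Reactants: 10 (3'R,6'R)-3'-hydroxy-α-cyclogeranyl phenyl sulfone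
Product: 11 silyl ether of 10
Conditions: TBSCl, imidazole, DMF, 20 °C
Reagents that add atoms: tert-butyldimethylsilyl chloride, CC(C)(C)[Si](C)(C)Cl
Why: Imidazole-promoted silylation of the secondary allylic alcohol gives an ether that should withstand the carbanion, Na(Hg) and ylide steps.

Step 8
Reactants: 11 silyl ether of 10; 12 (E)-4-acetoxy-2-methylbut-2-enal
Product: 15 β-acetoxy sulfone diacetate, via lithiated sulfone 13 (not isolated), via lithium alkoxide 14 (not isolated)
Conditions: n-BuLi, THF, −78 °C; then 12, −78 °C; then Ac2O, −78 to 0 °C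
Reagents that add atoms: acetic anhydride, CC(=O)OC(C)=O
Why: First half of a Julia–Lythgoe olefination, in which the α-sulfonyl carbanion at C7' adds 1,2 to the formyl group at −78 °C and the alkoxide is acetylated before it can revert, the new centres at C7' and C8' being removed in step 9.

Step 9
Reactants: 15 β-acetoxy sulfone diacetate
Product: 17 ε-C15 dienol, via dienyl acetate 16 (not isolated)
Conditions: Na(Hg) (6% Na), Na2HPO4, THF/MeOH, −20 °C; then K2CO3, MeOH, 20 °C
Reagents that add atoms: none
Why: Julia–Lythgoe reductive elimination, in which electron transfer to the aryl sulfone cleaves the C7'–S bond, the C7' anion expels the 8'-acetate to give the conjugated E-C7'=C8' alkene through the equilibrating intermediate, and carbonate methanolysis then frees the primary alcohol.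

Step 10
Reactants: 17 ε-C15 dienol
Product: 19 ε-C15 phosphonium bromide, via dienyl bromide 18 (not isolated)
Conditions: CBr4, PPh3, CH2Cl2, 0 °C; then PPh3, MeCN, 20 °C
Reagents that add atoms: carbon tetrabromide, BrC(Br)(Br)Br; triphenylphosphine, c1ccc(cc1)P(c1ccccc1)c1ccccc1
Why: Appel bromination of the primary dienylic alcohol under neutral conditions and SN2 quaternisation of triphenylphosphine should give the salt without touching the allylic silyl ether or C6'.

Step 11
Reactants: 19 ε-C15 phosphonium bromide; 20 (2E,4E,6E)-2,7-dimethylocta-2,4,6-trienedial (excess)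
Product: 21 ε-C25 aldehyde
Conditions: NaOMe, MeOH/CH2Cl2, 0 to 20 °C; then heptane, reflux
Reagents that add atoms: none
Why: Wittig olefination of one formyl group of the dialdehyde by the semi-stabilised ylide forms C11'=C12', and heating equilibrates the Z isomer of the new bond to the all-E aldehyde.

Step 12
Reactants: 22 ketoisophorone
Product: 23 (6R)-levodione
Conditions: ene-reductase OYE2, NADP+ (cat.), D-glucose, glucose dehydrogenase, KH2PO4/K2HPO4 buffer pH 6.5, 30 °C
Reagents that add atoms: none
Why: Old-yellow-enzyme ene-reduction adds hydride and a proton trans across the enedione alkene and sets the methyl-bearing centre as R under enzyme control, with the cofactor recycled by glucose dehydrogenase.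

Step 13
Reactants: 23 (6R)-levodione
Product: 24 (4R,6R)-actinol
Conditions: LiBH(s-Bu)3 (1.05 equiv), THF, −78 °C; then H2O
Reagents that add atoms: none
Why: The bulky hydride should reduce only the unhindered C4 carbonyl and attack equatorially, away from the axial C2 methyl group, giving the axial alcohol trans to the equatorial 6-methyl group (4R, substrate control).

Step 14
Reactants: 24 (4R,6R)-actinol
Product: 25 actinol silyl ether
Conditions: TBSCl, imidazole, DMF, 20 °C
Reagents that add atoms: tert-butyldimethylsilyl chloride, CC(C)(C)[Si](C)(C)Cl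
Why: Standard silylation protects the hydroxyl for the enolate, hydride and oxidation steps.

Step 15
Reactants: 25 actinol silyl ether
Product: 27 (R)-enol triflate, via lithium enolate 26 (not isolated)
Conditions: LiN(i-Pr)2, THF, −78 to 0 °C; then PhNTf2, −78 to 20 °C
Reagents that add atoms: N-phenylbis(trifluoromethanesulfonimide), FC(F)(F)S(=O)(=O)N(c1ccccc1)S(=O)(=O)C(F)(F)F
Why: Deprotonation at the only α-hydrogen gives the tetrasubstituted enolate, whose O-sulfonylation yields the vinyl triflate, the methyl-bearing centre having done its work and being removed here.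

Step 16
Reactants: 27 (R)-enol triflate
Product: 28 methyl (R)-cyclohexenecarboxylate
Conditions: Pd(OAc)2, PPh3, CO (1 atm), MeOH, Et3N, DMF, 60 °C
Reagents that add atoms: carbon monoxide, [C-]#[O+]; methanol, CO
Why: Palladium-catalysed alkoxycarbonylation, in which oxidative addition of the vinyl triflate to zerovalent palladium, CO insertion and methanolysis of the acyl complex give the unsaturated ester.

Step 17
Reactants: 28 methyl (R)-cyclohexenecarboxylate
Product: 29 (R)-3-silyloxy-β-cyclogeraniol
Conditions: i-Bu2AlH, CH2Cl2, −78 to 0 °C; then aq KNaC4H4O6 (potassium sodium tartrate)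
Reagents that add atoms: none
Why: 1,2-Reduction of the conjugated ester by i-Bu2AlH should give the allylic alcohol with the silyl ether intact.

Step 18
Reactants: 29 (R)-3-silyloxy-β-cyclogeraniol
Product: 30 anti epoxy alcohol
Conditions: Ti(Oi-Pr)4 (0.2 equiv), D-(−)-diethyl tartrate (0.24 equiv), t-BuOOH (in decane), 4 Å molecular sieves, CH2Cl2, −20 °C
Reagents that add atoms: tert-butyl hydroperoxide, CC(C)(C)OO
Why: Katsuki–Sharpless asymmetric epoxidation under reagent control, in which the complex formed from Ti(Oi-Pr)4 and D-(−)-diethyl tartrate delivers oxygen to the face of the tetrasubstituted C5=C6 alkene anti to the silyloxy group and so sets C5 (R) and C6 together.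

Step 19
Reactants: 30 anti epoxy alcohol
Product: 31 epoxy aldehyde
Conditions: (n-Pr4N)RuO4 (5 mol %), N-methylmorpholine N-oxide, 4 Å molecular sieves, CH2Cl2, 20 °C
Reagents that add atoms: none
Why: Ley–Griffith oxidation under neutral conditions should give the aldehyde without opening the epoxide, and the product has no α-hydrogen to epimerise.

Step 20
Reactants: 31 epoxy aldehyde; 32 triethyl (E)-3-methyl-4-phosphonocrotonate
Product: 34 epoxy C15 dienoate, via lithiated phosphonate 33 (not isolated)
Conditions: 32, LiN(SiMe3)2, THF, −78 °C; then 31, −78 to 0 °C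
Reagents that add atoms: none
Why: Horner–Wadsworth–Emmons olefination, in which the vinylogous phosphonate anion reacts at the carbon next to phosphorus and should give E-C7=C8 together with mainly E-C9=C10, the minor 9Z isomer being removed by chromatography.

Step 21
Reactants: 34 epoxy C15 dienoate
Product: 35 epoxy C15 dienol
Conditions: i-Bu2AlH, CH2Cl2, −78 °C; then aq KNaC4H4O6 (potassium sodium tartrate)
Reagents that add atoms: none
Why: 1,2-Reduction of the dienoate by i-Bu2AlH at low temperature should leave the epoxide and the silyl ether untouched.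

Step 22
Reactants: 35 epoxy C15 dienol
Product: 37 epoxy C15 phosphonium bromide, via epoxy dienyl bromide 36 (not isolated)
Conditions: CBr4, PPh3, Et3N (trace), CH2Cl2, −20 °C; then PPh3, MeCN, 20 °C, dark
Reagents that add atoms: carbon tetrabromide, BrC(Br)(Br)Br; triphenylphosphine, c1ccc(cc1)P(c1ccccc1)c1ccccc1
Why: Appel bromination in the presence of a trace of amine followed by SN2 quaternisation avoids the acid that would rearrange the 5,6-epoxide to the furanoid oxide.

Step 23
Reactants: 21 ε-C25 aldehyde; 37 epoxy C15 phosphonium bromide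
Product: 38 bis-silyl lutein 5,6-epoxide
Conditions: NaOMe, MeOH/CH2Cl2, 0 to 20 °C, argon, dark; then heptane, 80 °C
Reagents that add atoms: none
Why: Wittig olefination of the C25 aldehyde with the epoxy dienyl ylide forms C11=C12 under mildly basic, acid-free conditions that the epoxide and C6' tolerate, and heating equilibrates the Z isomer of the new bond to all-E.

Step 24
Reactants: 38 bis-silyl lutein 5,6-epoxide
Product: 39 lutein 5,6-epoxide
Conditions: n-Bu4NF, THF, 20 °C, dark
Reagents that add atoms: none
Why: Fluoride cleaves both silicon–oxygen bonds under non-acidic conditions that preserve the epoxide and the allylic C3' alcohol.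

Step 25
Reactants: 39 lutein 5,6-epoxide; 40 palmitoyl chloride
Product: 41 lutein 5,6-epoxide dipalmitate (target)
Conditions: 40 (2.5 equiv in all), pyridine, DMAP (cat.), CH2Cl2, 0 to 20 °C, dark
Reagents that add atoms: palmitoyl chloride (the second equivalent of 40), CCCCCCCCCCCCCCCC(=O)Cl
Why: Acylation of both secondary hydroxyls, each by one equivalent of the acid chloride under nucleophilic catalysis, with excess pyridine trapping HCl so that the epoxide is not rearranged, should give the diester with all stereocentres unchanged.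

Compound list
1 | geraniol | CC(C)=CCC/C(C)=C/CO | starting material
2 | geranyl bromide | CC(C)=CCC/C(C)=C/CBr | intermediate
3 | sodium benzenesulfinate | [Na+].[O-]S(=O)c1ccccc1 | starting material
4 | (E)-geranyl phenyl sulfone | CC(C)=CCC/C(C)=C/CS(=O)(=O)c1ccccc1 | intermediate
5 | (S)-1,1'-bi-2-naphthol (S axis, not expressible in plain SMILES) | Oc1ccc2ccccc2c1-c1c(O)ccc2ccccc12 | starting material
6 | 2-fluorobenzyl bromide | Fc1ccccc1CBr | starting material
7 | (S)-2'-(2-fluorobenzyloxy)-1,1'-binaphthalen-2-ol (S axis, not expressible in plain SMILES) | Oc1ccc2ccccc2c1-c1c(OCc2ccccc2F)ccc2ccccc12 | intermediate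
8 | (R)-α-cyclogeranyl phenyl sulfone, {[(1R)-2,6,6-trimethylcyclohex-2-en-1-yl]methanesulfonyl}benzene | O=S(=O)(c1ccccc1)C[C@H]1C(C)=CCCC1(C)C | intermediate
9 | (4R)-3,5,5-trimethyl-4-[(phenylsulfonyl)methyl]cyclohex-2-en-1-one | O=S(=O)(c1ccccc1)C[C@H]1C(C)=CC(=O)CC1(C)C | intermediate
10 | (1R,4R)-3,5,5-trimethyl-4-[(phenylsulfonyl)methyl]cyclohex-2-en-1-ol | O=S(=O)(c1ccccc1)C[C@H]1C(C)=C[C@H](O)CC1(C)C | intermediate
11 | tert-butyldimethylsilyl ether of 10 | O=S(=O)(c1ccccc1)C[C@H]1C(C)=C[C@H](O[Si](C)(C)C(C)(C)C)CC1(C)C | intermediate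
12 | (E)-4-acetoxy-2-methylbut-2-enal | CC(=O)OC/C=C(\C)C=O | starting material
13 | α-lithio derivative of sulfone 11 | O=S(=O)(c1ccccc1)C([Li])[C@H]1C(C)=C[C@H](O[Si](C)(C)C(C)(C)C)CC1(C)C | intermediate (not isolated)
14 | lithium alkoxide of the β-hydroxy sulfone (mixture at C7' and C8') | [Li+].[O-]C(/C(C)=C/COC(C)=O)C([C@H]1C(C)=C[C@H](O[Si](C)(C)C(C)(C)C)CC1(C)C)S(=O)(=O)c1ccccc1 | intermediate (not isolated)
15 | β-acetoxy sulfone diacetate (mixture at C7' and C8') | O=S(=O)(c1ccccc1)C(C(OC(C)=O)/C(C)=C/COC(C)=O)[C@H]1C(C)=C[C@H](O[Si](C)(C)C(C)(C)C)CC1(C)C | intermediate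
16 | (2E,4E)-5-[(1R,4R)-4-(tert-butyldimethylsilyloxy)-2,6,6-trimethylcyclohex-2-en-1-yl]-3-methylpenta-2,4-dien-1-yl acetate | CC(=O)OC/C=C(C)/C=C/[C@H]1C(C)=C[C@H](O[Si](C)(C)C(C)(C)C)CC1(C)C | intermediate (not isolated)
17 | (2E,4E)-5-[(1R,4R)-4-(tert-butyldimethylsilyloxy)-2,6,6-trimethylcyclohex-2-en-1-yl]-3-methylpenta-2,4-dien-1-ol | OC/C=C(C)/C=C/[C@H]1C(C)=C[C@H](O[Si](C)(C)C(C)(C)C)CC1(C)C | intermediate
18 | corresponding (2E,4E)-dienyl bromide | BrC/C=C(C)/C=C/[C@H]1C(C)=C[C@H](O[Si](C)(C)C(C)(C)C)CC1(C)C | intermediate (not isolated)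
19 | [(2E,4E)-5-[(1R,4R)-4-(tert-butyldimethylsilyloxy)-2,6,6-trimethylcyclohex-2-en-1-yl]-3-methylpenta-2,4-dien-1-yl]triphenylphosphonium bromide | [Br-].c1ccccc1[P+](c1ccccc1)(c1ccccc1)C/C=C(C)/C=C/[C@H]1C(C)=C[C@H](O[Si](C)(C)C(C)(C)C)CC1(C)C | intermediate
20 | (2E,4E,6E)-2,7-dimethylocta-2,4,6-trienedial | O=C/C(C)=C/C=C/C=C(C)/C=O | starting material
21 | (2E,4E,6E,8E,10E,12E)-13-[(1R,4R)-4-(tert-butyldimethylsilyloxy)-2,6,6-trimethylcyclohex-2-en-1-yl]-2,7,11-trimethyltrideca-2,4,6,8,10,12-hexaenal | O=C/C(C)=C/C=C/C=C(C)/C=C/C=C(C)/C=C/[C@H]1C(C)=C[C@H](O[Si](C)(C)C(C)(C)C)CC1(C)C | intermediate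
22 | ketoisophorone | CC1=CC(=O)CC(C)(C)C1=O | starting material
23 | (6R)-2,2,6-trimethylcyclohexane-1,4-dione (levodione) | C[C@@H]1CC(=O)CC(C)(C)C1=O | intermediate
24 | (4R,6R)-4-hydroxy-2,2,6-trimethylcyclohexan-1-one (actinol) | C[C@@H]1C[C@@H](O)CC(C)(C)C1=O | intermediate
25 | (4R,6R)-4-(tert-butyldimethylsilyloxy)-2,2,6-trimethylcyclohexan-1-one | C[C@@H]1C[C@@H](O[Si](C)(C)C(C)(C)C)CC(C)(C)C1=O | intermediate
26 | lithium (R)-4-(tert-butyldimethylsilyloxy)-2,6,6-trimethylcyclohex-1-en-1-olate | CC1=C(O[Li])C(C)(C)C[C@H](O[Si](C)(C)C(C)(C)C)C1 | intermediate (not isolated)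
27 | (R)-4-(tert-butyldimethylsilyloxy)-2,6,6-trimethylcyclohex-1-en-1-yl trifluoromethanesulfonate | CC1=C(OS(=O)(=O)C(F)(F)F)C(C)(C)C[C@H](O[Si](C)(C)C(C)(C)C)C1 | intermediate
28 | methyl (R)-4-(tert-butyldimethylsilyloxy)-2,6,6-trimethylcyclohex-1-ene-1-carboxylate | CC1=C(C(=O)OC)C(C)(C)C[C@H](O[Si](C)(C)C(C)(C)C)C1 | intermediate
29 | [(R)-4-(tert-butyldimethylsilyloxy)-2,6,6-trimethylcyclohex-1-en-1-yl]methanol | CC1=C(CO)C(C)(C)C[C@H](O[Si](C)(C)C(C)(C)C)C1 | intermediate
30 | [(1R,4S,6R)-4-(tert-butyldimethylsilyloxy)-2,2,6-trimethyl-7-oxabicyclo[4.1.0]heptan-1-yl]methanol | CC(C)(C)[Si](C)(C)O[C@H]1CC(C)(C)[C@]2(CO)O[C@]2(C)C1 | intermediate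
31 | (1S,4S,6R)-4-(tert-butyldimethylsilyloxy)-2,2,6-trimethyl-7-oxabicyclo[4.1.0]heptane-1-carbaldehyde | CC(C)(C)[Si](C)(C)O[C@H]1CC(C)(C)[C@]2(C=O)O[C@]2(C)C1 | intermediate
32 | ethyl (E)-4-(diethoxyphosphoryl)-3-methylbut-2-enoate | CCOC(=O)/C=C(\C)CP(=O)(OCC)OCC | starting material
33 | lithium salt of the phosphonate carbanion of 32 | [Li+].CCOC(=O)/C=C(\C)[CH-]P(=O)(OCC)OCC | intermediate (not isolated)
34 | ethyl (2E,4E)-5-[(1S,4S,6R)-4-(tert-butyldimethylsilyloxy)-2,2,6-trimethyl-7-oxabicyclo[4.1.0]heptan-1-yl]-3-methylpenta-2,4-dienoate | CC(C)(C)[Si](C)(C)O[C@H]1CC(C)(C)[C@]2(/C=C/C(C)=C/C(=O)OCC)O[C@]2(C)C1 | intermediate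
35 | (2E,4E)-5-[(1S,4S,6R)-4-(tert-butyldimethylsilyloxy)-2,2,6-trimethyl-7-oxabicyclo[4.1.0]heptan-1-yl]-3-methylpenta-2,4-dien-1-ol | CC(C)(C)[Si](C)(C)O[C@H]1CC(C)(C)[C@]2(/C=C/C(C)=C/CO)O[C@]2(C)C1 | intermediate
36 | corresponding (2E,4E)-epoxy dienyl bromide | CC(C)(C)[Si](C)(C)O[C@H]1CC(C)(C)[C@]2(/C=C/C(C)=C/CBr)O[C@]2(C)C1 | intermediate (not isolated)
37 | [(2E,4E)-5-[(1S,4S,6R)-4-(tert-butyldimethylsilyloxy)-2,2,6-trimethyl-7-oxabicyclo[4.1.0]heptan-1-yl]-3-methylpenta-2,4-dien-1-yl]triphenylphosphonium bromide | CC(C)(C)[Si](C)(C)O[C@H]1CC(C)(C)[C@]2(/C=C/C(C)=C/C[P+](c3ccccc3)(c3ccccc3)c3ccccc3)O[C@]2(C)C1.[Br-] | intermediate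
38 | (3S,5R,6S,3'R,6'R)-3,3'-bis(tert-butyldimethylsilyloxy)-5,6-epoxy-5,6-dihydro-β,ε-carotene | CC(C)(C)[Si](C)(C)O[C@H]1CC(C)(C)[C@]2(/C=C/C(C)=C/C=C/C(C)=C/C=C/C=C(C)/C=C/C=C(C)/C=C/[C@H]3C(C)=C[C@H](O[Si](C)(C)C(C)(C)C)CC3(C)C)O[C@]2(C)C1 | intermediate
39 | (3S,5R,6S,3'R,6'R)-5,6-epoxy-5,6-dihydro-β,ε-carotene-3,3'-diol (lutein 5,6-epoxide) | O[C@H]1CC(C)(C)[C@]2(/C=C/C(C)=C/C=C/C(C)=C/C=C/C=C(C)/C=C/C=C(C)/C=C/[C@H]3C(C)=C[C@H](O)CC3(C)C)O[C@]2(C)C1 | intermediate
40 | palmitoyl chloride | CCCCCCCCCCCCCCCC(=O)Cl | starting material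
41 | (3S,5R,6S,3'R,6'R)-5,6-epoxy-5,6-dihydro-β,ε-carotene-3,3'-diyl dihexadecanoate | CCCCCCCCCCCCCCCC(=O)O[C@H]1CC(C)(C)[C@]2(/C=C/C(C)=C/C=C/C(C)=C/C=C/C=C(C)/C=C/C=C(C)/C=C/[C@H]3C(C)=C[C@H](OC(=O)CCCCCCCCCCCCCCC)CC3(C)C)O[C@]2(C)C1 | target

Total step count: 25 (steps 1–11 for the ε half including the one-step preparation of the chiral acid component, steps 12–22 for the epoxy half, steps 23–25 for union and finishing).
Longest linear sequence: 14 steps, from ketoisophorone 22 through steps 12–25 to 41 (the geraniol branch needs 13).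

Steps most likely to fail

Step 4 (Proposed new method). Enantiofacial discrimination may be weak, because the sulfone-deactivated C5'=C6' alkene may engage late and leave a free C1' cation that has lost contact with the chiral proton donor. Proton loss may also drift towards C6' or the methyl group. Fallback with known chemistry, setting out from 4: racemic Brønsted-acid cyclisation (H2SO4 in acetic acid, 0 °C) should give racemic α-cyclogeranyl phenyl sulfone F1. Oxidation as in step 5 should give the racemic enone F2, and reduction as in step 6 the racemic trans alcohol F3. Esterification with (S)-O-methylmandelic acid (DCC, DMAP) should give two diastereomeric esters, the (1R,4R)-alcohol ester F4 and the (1S,4S)-alcohol ester F5, to be separated by chromatography or crystallisation. Methanolysis of F4 (K2CO3, MeOH) returns to the route at 10.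

Step 6. Hydride delivery may prefer the other face if the ring reacts through the conformer with the sulfonylmethyl arm pseudo-equatorial, which would place the hydroxyl cis to the arm. Fallback, setting out from 9: Luche reduction (NaBH4, CeCl3, MeOH, −78 °C) followed by separation of the epimers gives the cis alcohol F6 alongside any 10. Mitsunobu inversion of F6 with 4-nitrobenzoic acid (PPh3, diisopropyl azodicarboxylate, THF) should give the (1R,4R) 4-nitrobenzoate F7 by SN2 displacement at C3'. Methanolysis of F7 (K2CO3, MeOH) returns to the route at 10.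

Step 9. Electron transfer may go astray, by competing reduction of the allylic 1,4-diacetate unit or by protonation of the C7' anion before acetate loss, which would give the saturated C7'–C8' bond. Fallback, setting out from 11: the lithiated sulfone (n-BuLi, THF, −78 °C) is alkylated with ethyl (E)-4-bromo-3-methylbut-2-enoate to the alkylated sulfone F8. DBU in THF should then eliminate benzenesulfinic acid across C7'–C8' by γ-deprotonation of the enoate, giving the (2E,4E)-dienoate F9. Reduction of F9 with i-Bu2AlH (CH2Cl2, −78 °C) returns to the route at 17.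

Further compounds
F1 | step 4 | racemic α-cyclogeranyl phenyl sulfone | O=S(=O)(c1ccccc1)CC1C(C)=CCCC1(C)C
F2 | step 4 | racemic 3,5,5-trimethyl-4-[(phenylsulfonyl)methyl]cyclohex-2-en-1-one | O=S(=O)(c1ccccc1)CC1C(C)=CC(=O)CC1(C)C
F3 | step 4 | racemic trans-3,5,5-trimethyl-4-[(phenylsulfonyl)methyl]cyclohex-2-en-1-ol (racemate, relative configuration drawn) | O=S(=O)(c1ccccc1)C[C@H]1C(C)=C[C@H](O)CC1(C)C
F4 | step 4 | (1R,4R)-3,5,5-trimethyl-4-[(phenylsulfonyl)methyl]cyclohex-2-en-1-yl (S)-2-methoxy-2-phenylacetate | O=S(=O)(c1ccccc1)C[C@H]1C(C)=C[C@H](OC(=O)[C@@H](OC)c2ccccc2)CC1(C)C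
F5 | step 4 | (1S,4S)-3,5,5-trimethyl-4-[(phenylsulfonyl)methyl]cyclohex-2-en-1-yl (S)-2-methoxy-2-phenylacetate | O=S(=O)(c1ccccc1)C[C@@H]1C(C)=C[C@@H](OC(=O)[C@@H](OC)c2ccccc2)CC1(C)C
F6 | step 6 | (1S,4R)-3,5,5-trimethyl-4-[(phenylsulfonyl)methyl]cyclohex-2-en-1-ol (cis alcohol) | O=S(=O)(c1ccccc1)C[C@H]1C(C)=C[C@@H](O)CC1(C)C
F7 | step 6 | (1R,4R)-3,5,5-trimethyl-4-[(phenylsulfonyl)methyl]cyclohex-2-en-1-yl 4-nitrobenzoate | O=S(=O)(c1ccccc1)C[C@H]1C(C)=C[C@H](OC(=O)c2ccc(cc2)[N+](=O)[O-])CC1(C)C
F8 | step 9 | ethyl (E)-5-[(1R,4R)-4-(tert-butyldimethylsilyloxy)-2,6,6-trimethylcyclohex-2-en-1-yl]-3-methyl-5-(phenylsulfonyl)pent-2-enoate (mixture at C7') | CCOC(=O)/C=C(\C)CC([C@H]1C(C)=C[C@H](O[Si](C)(C)C(C)(C)C)CC1(C)C)S(=O)(=O)c1ccccc1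
F9 | step 9 | ethyl (2E,4E)-5-[(1R,4R)-4-(tert-butyldimethylsilyloxy)-2,6,6-trimethylcyclohex-2-en-1-yl]-3-methylpenta-2,4-dienoate | CCOC(=O)/C=C(C)/C=C/[C@H]1C(C)=C[C@H](O[Si](C)(C)C(C)(C)C)CC1(C)C
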